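The runs are simulated for an exercise; noise was put on by code.

Time is what you must pick for this flask. The isomer of the product rises early, then fades, and theta, charged with more protic impurity than beta, holds less of it at the last reading. So I solve each end from the readings, as fractions of the charge, and join them.

| flask | starting material | protic impurity | catalyst | remark | time |
|---|---|---|---|---|---|
| beta | 17 mM | 4.2 mM | 0.43 mM | run made earlier |  |
| theta | 17 mM | 17 mM | 0.43 mM | run made earlier |  |
| flask | 17 mM | 8.50 mM | 0.43 mM |  | 15 d |

| run | time / d | isomer of the product / % | target / % |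
|---|---|---|---|
| beta | 0.333 | 8.8 | 12.0 |
| beta | 0.625 | 13.8 | 13.5 |
| beta | 1.04 | 16.1 | 13.4 |
| beta | 2.08 | 17.6 | 11.8 |
| beta | 4.00 | 14.1 | 10.5 |
| beta | 6.00 | 14.5 | 8.9 |
| beta | 12.0 | 9.5 | 6.1 |
| theta | 0.333 | 9.1 | 10.0 |
| theta | 0.625 | 10.4 | 10.8 |
| theta | 1.04 | 11.7 | 9.5 |
| theta | 2.08 | 9.2 | 6.1 |
| theta | 4.00 | 5.9 | 3.0 |
| theta | 6.00 | 3.1 | 2.0 |
| theta | 12.0 | 0.9 | 1.4 |

(scatter of a reading: 0.5 percentage points)

- when, up to 15 d, the flask holds most isomer of the product
- the amount of isomer of the product, in percent of the starting material charged, at that time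

- a reading or a percentage of target counts all its forms, free or not

Take the late end first. The beta isomer falls at 0.0622 d⁻¹ with 0.247 equivalents of impurity, and the theta isomer at 0.268 d⁻¹ with 1.00. Call the apparent first-order fall per equivalent of impurity charged the quench number. The two runs give nearly the same value, so I take their mean, 0.260 d⁻¹. This flask, with 0.500 equivalents, should then fall at 0.130 d⁻¹.

At the early end, the first readings, 8.8% and 9.1%, agree within the scatter, so the rise is about 0.269 d⁻¹ of the charge. To join the ends, run the late lines back to zero time: they start at 20.0% and 15.5%, which interpolates to 18.5% for this flask. A curve A(exp(−λt) − exp(−ft)) with that start and rise has f = 1.58 d⁻¹. My reckoning therefore peaks at 1.72 d with 13.6%.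

The forecast, reasoning that “decay scales roughly with impurity”, says 1.4 d and 14.8%, which is earlier and higher than mine.

The flask gives 1.39 d and 14.9%, so the forecast stands. The top is broad: the flask still holds 13.1% at 2.78 d.

    starting material + catalyst ⇌ target + catalyst, rate k1*[starting material]*[catalyst] forward; the back reaction follows from the equilibrium constant (K = 0.264, k = 0.0188 M⁻¹ s⁻¹)
    target ⇌ isomer of the product (K = 1.43, k = 4.71 × 10⁻⁶ s⁻¹)
    isomer of the product ⇌ starting material (k = 1.13 × 10⁻⁵ s⁻¹)
    starting material + protic impurity → quenched substrate (k = 7.59 × 10⁻⁴ M⁻¹ s⁻¹)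
    crystals ⇌ target, rate k5*(cs5 - [target]) while solid is left; crystals form when [target] > cs5 (solubility = 12.0 mM, k = 2.88 × 10⁻⁴ s⁻¹)
    starting material → uncatalysed product (k = 9.49 × 10⁻⁷ s⁻¹)

Run from the best at the flask's quench rate, the isomer should reach 2.54% at 15.0 d. The flask holds 5.09%, with 1.8% of the impurity left: over that stretch the quench number gives too steep a fall.

For the flask stopped at 4.00 d, the same fall gives 10.6%; it holds 11.2%.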